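**Retrosynthetic overview**
1. Target 13 comes from its N-(2,4-dimethoxybenzyl) imide 12 by acidolytic removal of the imide protecting group in the last step.
2. 12 is cut into the ortho-ethynyl trifluoroacetanilide 5 and the 3-bromo-4-(imidazolyl)maleimide 10. One palladium-catalysed aminopalladation–reductive elimination cascade makes the indole N1–C2 bond, which closes the pyrrole ring of the indole, and the indole C3–maleimide C3 bond, which joins the two halves.
3. Enabling feature: indole C3 carries the maleimide and indole C2 carries only hydrogen, so N1–C2=C3 maps onto an anilide nitrogen plus the two carbons of a terminal alkyne. The partner carbon, C3 of the maleimide ring, is a vinylic carbon of an ene-dione whose C–Br bond adds readily to zerovalent palladium.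
4. 10 comes from dibromomaleimide 8 and stannane 9 (mono-Stille), and 8 from dibromomaleic anhydride 6 and amine 7. 5 comes from 5-bromo-2-iodoaniline 1 by Sonogashira coupling, desilylation and trifluoroacetylation.
5. Ring order: the imidazole and benzene rings are bought, the maleimide ring is fixed as the imide in step 4, and the pyrrole ring of the indole is closed last, in step 6.

Key step: step 6

Remark: the target has no stereocenter, so no stereocontrol is needed; compounds 1, 2, 6, 7 and 9 are taken as catalogue chemicals.

Step 1
Reactants: 1 5-bromo-2-iodoaniline; 2 ethynyltrimethylsilane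
Product: 3 5-bromo-2-[(trimethylsilyl)ethynyl]aniline
Conditions: PdCl2(PPh3)2 (2 mol %), CuI (4 mol %), Et3N, THF, rt
Reagents that add atoms: none
Why: Sonogashira coupling, in which zerovalent palladium inserts into the C–I bond far faster than into the C–Br bond at room temperature, so only the iodide should be alkynylated.

Step 2
Reactants: 3 5-bromo-2-[(trimethylsilyl)ethynyl]aniline
Product: 4 5-bromo-2-ethynylaniline
Conditions: K2CO3 (0.2 equiv), MeOH, rt
Reagents that add atoms: none
Why: Base-catalysed methanolysis of the C(sp)–Si bond (protodesilylation) should free the terminal alkyne without touching the aryl bromide or the amine.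

Step 3
Reactants: 4 5-bromo-2-ethynylaniline
Product: 5 N-(5-bromo-2-ethynylphenyl)-2,2,2-trifluoroacetamide
Conditions: (CF3CO)2O (1.1 equiv), pyridine, CH2Cl2, 0 °C
Reagents that add atoms: trifluoroacetic anhydride, O=C(OC(=O)C(F)(F)F)C(F)(F)F
Why: N-acylation of the aniline should be clean and gives the acidic N–H that carbonate can deprotonate in the key step.

Step 4
Reactants: 6 2,3-dibromomaleic anhydride; 7 2,4-dimethoxybenzylamine
Product: 8 3,4-dibromo-1-(2,4-dimethoxybenzyl)-1H-pyrrole-2,5-dione
Conditions: AcOH, 100 °C
Reagents that add atoms: none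
Why: Imide formation by condensation, in which the amine opens the anhydride to the maleamic acid and hot acetic acid drives cyclodehydration.

Step 5
Reactants: 8 3,4-dibromo-1-(2,4-dimethoxybenzyl)-1H-pyrrole-2,5-dione (1.5 equiv); 9 1-methyl-5-(tributylstannyl)-1H-imidazole
Product: 10 3-bromo-1-(2,4-dimethoxybenzyl)-4-(1-methyl-1H-imidazol-5-yl)-1H-pyrrole-2,5-dione
Conditions: Pd(PPh3)4 (5 mol %), CuI (10 mol %), DMF, 50 °C
Reagents that add atoms: none
Why: Stille cross-coupling, in which the second C–Br bond is deactivated once the electron-donating imidazolyl group is conjugated with the ene-dione and 8 is in excess, so mono-coupling should prevail.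

Step 6
Reactants: 5 N-(5-bromo-2-ethynylphenyl)-2,2,2-trifluoroacetamide; 10 3-bromo-1-(2,4-dimethoxybenzyl)-4-(1-methyl-1H-imidazol-5-yl)-1H-pyrrole-2,5-dione
Product: 12 3-(6-bromo-1H-indol-3-yl)-1-(2,4-dimethoxybenzyl)-4-(1-methyl-1H-imidazol-5-yl)-1H-pyrrole-2,5-dione, via the N-trifluoroacetyl indole 11 (not isolated)
Conditions: Pd(PPh3)4 (5 mol %), K2CO3 (3 equiv), MeCN, 50 °C; then H2O work-up
Reagents that add atoms: none
Why: Zerovalent palladium should insert into the vinylic C–Br bond of 10 to give a σ-maleimidyl divalent palladium bromide that binds the alkyne of 5; the carbonate-generated trifluoroacetamidate nitrogen then attacks the terminal alkyne carbon anti to the metal, and reductive elimination from the resulting indol-3-yl(maleimidyl)palladium forms the indole C3–maleimide C3 bond and returns zerovalent palladium. The closest known reaction type is the aminopalladation–reductive elimination annulation of ortho-alkynyl trifluoroacetanilides with vinyl or aryl halides and triflates (Cacchi indole synthesis), which includes terminal ortho-ethynyl anilides as the alkyne partner and bromomaleimides as the electrophile. The pyrrole ring of the indole closes by 5-endo-dig N1–C2 bond formation, and no stereocenter is created. The step needs chemoselectivity between the two C–Br bonds and attachment at C3 instead of C2, which would arise from C–H alkynylation of the terminal alkyne followed by cyclisation. The first is secured by the much more electron-poor vinylic bromide of the ene-dione at mild temperature, the second by the acidic N–H held ortho to the alkyne and by the absence of copper salts and amine bases. The N-trifluoroacetyl group of 11 should be lost to carbonate and water on work-up, so the free N–H indole 12 is isolated.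

Step 7
Reactants: 12 3-(6-bromo-1H-indol-3-yl)-1-(2,4-dimethoxybenzyl)-4-(1-methyl-1H-imidazol-5-yl)-1H-pyrrole-2,5-dione
Product: 13 didemnimide D, 3-(6-bromo-1H-indol-3-yl)-4-(1-methyl-1H-imidazol-5-yl)-1H-pyrrole-2,5-dione
Conditions: CF3CO2H, anisole (10 equiv), reflux; then aqueous NaHCO3
Reagents that add atoms: none
Why: Acidolytic N-debenzylation, in which the electron-rich benzylic C–N bond of the imide ionises and the 2,4-dimethoxybenzyl cation is captured by anisole (Friedel–Crafts alkylation), while the aryl bromide, the protonated imidazole and the deactivated indole should be untouched.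

**Compound list**
1 | 5-bromo-2-iodoaniline | Nc1cc(Br)ccc1I | starting material
2 | ethynyltrimethylsilane | C#C[Si](C)(C)C | starting material
3 | 5-bromo-2-[(trimethylsilyl)ethynyl]aniline | Nc1cc(Br)ccc1C#C[Si](C)(C)C | intermediate
4 | 5-bromo-2-ethynylaniline | Nc1cc(Br)ccc1C#C | intermediate
5 | N-(5-bromo-2-ethynylphenyl)-2,2,2-trifluoroacetamide | O=C(Nc1cc(Br)ccc1C#C)C(F)(F)F | intermediate
6 | 2,3-dibromomaleic anhydride (3,4-dibromofuran-2,5-dione) | O=C1OC(=O)C(Br)=C1Br | starting material
7 | 2,4-dimethoxybenzylamine | COc1ccc(CN)c(OC)c1 | starting material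
8 | 3,4-dibromo-1-(2,4-dimethoxybenzyl)-1H-pyrrole-2,5-dione | COc1ccc(CN2C(=O)C(Br)=C(Br)C2=O)c(OC)c1 | intermediate
9 | 1-methyl-5-(tributylstannyl)-1H-imidazole | CCCC[Sn](CCCC)(CCCC)c1cncn1C | starting material
10 | 3-bromo-1-(2,4-dimethoxybenzyl)-4-(1-methyl-1H-imidazol-5-yl)-1H-pyrrole-2,5-dione | COc1ccc(CN2C(=O)C(Br)=C(c3cncn3C)C2=O)c(OC)c1 | intermediate
11 | 3-[6-bromo-1-(trifluoroacetyl)-1H-indol-3-yl]-1-(2,4-dimethoxybenzyl)-4-(1-methyl-1H-imidazol-5-yl)-1H-pyrrole-2,5-dione | COc1ccc(CN2C(=O)C(c3cn(C(=O)C(F)(F)F)c4cc(Br)ccc34)=C(c3cncn3C)C2=O)c(OC)c1 | intermediate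
12 | 3-(6-bromo-1H-indol-3-yl)-1-(2,4-dimethoxybenzyl)-4-(1-methyl-1H-imidazol-5-yl)-1H-pyrrole-2,5-dione | COc1ccc(CN2C(=O)C(c3c[nH]c4cc(Br)ccc34)=C(c3cncn3C)C2=O)c(OC)c1 | intermediate
13 | didemnimide D, 3-(6-bromo-1H-indol-3-yl)-4-(1-methyl-1H-imidazol-5-yl)-1H-pyrrole-2,5-dione | Cn1cncc1C1=C(c2c[nH]c3cc(Br)ccc23)C(=O)NC1=O | target

**Step count**
Total: 7 steps. Longest linear sequence: 5 steps (steps 1, 2, 3, 6, 7).

**Steps most likely to fail**

Step 6. The maleimidyl palladium intermediate may be intercepted by the terminal C–H of the alkyne, giving alkynylation and later cyclisation with the maleimide on C2. Alternatively, the aminopalladation intermediate may be protonated before reductive elimination, so the indole ring closes without the C–C bond. The fallback sets out from 10. Commercial 6-bromoindole is deprotonated with EtMgBr in THF/toluene to give (6-bromo-1H-indol-1-yl)magnesium bromide F1. This ambident nucleophile should attack the bromine-bearing carbon of 10 through its C3 at 60 °C (conjugate addition–elimination, the established indolyl Grignard route to indolylmaleimides) and give 12, where the route is rejoined.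

Step 5. Mono-selectivity may be lost through a second coupling at the remaining C–Br bond, or the electron-rich stannane may undergo protodestannylation before transmetalation. The fallback sets out from 7 and avoids the coupling altogether.
- Commercial 2-(1-methyl-1H-imidazol-5-yl)acetic acid hydrochloride is coupled with 7 (EDC·HCl, HOBt, iPr2NEt, DMF) to give N-(2,4-dimethoxybenzyl)-2-(1-methyl-1H-imidazol-5-yl)acetamide F2.
- Perkin-type condensation of F2 with dimethyl oxalate (KOtBu, THF, 0 °C to rt) should close the imide ring and give 1-(2,4-dimethoxybenzyl)-3-hydroxy-4-(1-methyl-1H-imidazol-5-yl)-1H-pyrrole-2,5-dione F3.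
- O-Sulfonylation (Tf2O, Et3N, CH2Cl2, −78 °C) gives 1-(2,4-dimethoxybenzyl)-4-(1-methyl-1H-imidazol-5-yl)-2,5-dioxo-2,5-dihydro-1H-pyrrol-3-yl trifluoromethanesulfonate F4.
- F4 takes the place of 10 under the conditions of step 6, vinyl triflates being standard partners of this annulation, and the route is rejoined at 12.

Step 7. Cleavage of the benzylic C–N bond of the imide may be incomplete, or the 2,4-dimethoxybenzyl cation may re-attach to the indole nucleus. The fallback sets out from 12. Saponification (KOH, aqueous EtOH, reflux) followed by acidification (aqueous HCl) should open the imide and re-close it, with loss of the amine, as 3-(6-bromo-1H-indol-3-yl)-4-(1-methyl-1H-imidazol-5-yl)furan-2,5-dione F5. Treatment of F5 with hexamethyldisilazane and MeOH in DMF at rt (anhydride-to-imide exchange) should give 13.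

**Further compounds**
F1 | step 6 | (6-bromo-1H-indol-1-yl)magnesium bromide | Br[Mg]n1ccc2ccc(Br)cc21
F2 | step 5 | N-(2,4-dimethoxybenzyl)-2-(1-methyl-1H-imidazol-5-yl)acetamide | COc1ccc(CNC(=O)Cc2cncn2C)c(OC)c1
F3 | step 5 | 1-(2,4-dimethoxybenzyl)-3-hydroxy-4-(1-methyl-1H-imidazol-5-yl)-1H-pyrrole-2,5-dione | COc1ccc(CN2C(=O)C(O)=C(c3cncn3C)C2=O)c(OC)c1
F4 | step 5 | 1-(2,4-dimethoxybenzyl)-4-(1-methyl-1H-imidazol-5-yl)-2,5-dioxo-2,5-dihydro-1H-pyrrol-3-yl trifluoromethanesulfonate | COc1ccc(CN2C(=O)C(OS(=O)(=O)C(F)(F)F)=C(c3cncn3C)C2=O)c(OC)c1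
F5 | step 7 | 3-(6-bromo-1H-indol-3-yl)-4-(1-methyl-1H-imidazol-5-yl)furan-2,5-dione | Cn1cncc1C1=C(c2c[nH]c3cc(Br)ccc23)C(=O)OC1=O
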